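**Retrosynthetic overview**
1. Last step: both phenolic C–OH bonds are made from C–Cl bonds. The two 4-hydroxyphenyl rings are carried through the route as 4-chlorophenyl rings.
2. Key disconnection: the O1–C2 bond of ring C. An open-chain phenol/2,4-dimethoxybenzylic alcohol is closed by a stereoconvergent SN1 cycloetherification, which sets C2.
3. C2–aryl and C2–H come from aryllithium opening of a 3,4-trans dihydrocoumarin followed by hydride, in one flask.
4. C3–benzyl comes from trans-selective lactone enolate alkylation. C4–styryl comes from Rh-catalysed asymmetric 1,4-addition to 7-methoxycoumarin, the only catalyst-set centre.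
5. Ring order: all four benzene rings are bought. The bought lactone ring protects the ring A phenol and relays stereochemistry, is then opened, and ring C is the only ring formed (step 4).

Assumption: the SMILES is read as (2R,3R,4R), that is 2,3-trans-3,4-trans, and caraganin C is taken to be this enantiomer.

**Step 1**
Reactants: 1 7-methoxycoumarin; 2 (E)-2-(4-chlorophenyl)vinylboronic acid
Product: 3 (4S)-4-[(E)-2-(4-chlorophenyl)ethenyl]-7-methoxychroman-2-one
Conditions: Rh(acac)(C2H4)2 (3 mol%), (S)-SEGPHOS (3.3 mol%), 2 (3 equiv in three portions), 1,4-dioxane/H2O 10:1, 60 °C, 16 h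
Reagents that add atoms: none
Why: Hayashi–Miyaura reaction (rhodium-catalysed asymmetric 1,4-addition): transmetalation gives a styryl complex of monovalent rhodium that inserts the coumarin C3=C4 bond on the face left open by (S)-SEGPHOS and water protonates the rhodium enolate, which sets C4 as S with retention of the E alkene (in the well-studied aryl series the (S)-ligand gives the (S)-4-substituted lactones and the CIP ranking at C4 is the same here) and leaves the C–Cl bond untouched.

**Step 2**
Reactants: 3 (4S)-4-[(E)-2-(4-chlorophenyl)ethenyl]-7-methoxychroman-2-one; 4 4-chlorobenzyl bromide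
Product: 6 (3R,4R)-3-(4-chlorobenzyl)-4-[(E)-2-(4-chlorophenyl)ethenyl]-7-methoxychroman-2-one, via lithium enolate 5 (not isolated)
Conditions: LiN(SiMe3)2 (1.1 equiv), THF, −78 °C, 30 min; 4 (1.3 equiv), −78 → −30 °C, 3 h
Reagents that add atoms: none
Why: Kinetic lithium enolate alkylation (SN2 on a benzylic bromide): the C4 styryl group sits pseudo-axial on the flat enolate and blocks one face, so 4 enters anti to it and gives the 3,4-trans lactone, which sets C3 as R (C4 is unchanged in space and is called R only because the CIP ranking changes).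

**Step 3**
Reactants: 6 (3R,4R)-3-(4-chlorobenzyl)-4-[(E)-2-(4-chlorophenyl)ethenyl]-7-methoxychroman-2-one; 7 1-bromo-2,4-dimethoxybenzene
Product: 10 (1RS,2R,3R,4E)-2-(4-chlorobenzyl)-5-(4-chlorophenyl)-1-(2,4-dimethoxyphenyl)-3-(2-hydroxy-4-methoxyphenyl)pent-4-en-1-ol, via 2,4-dimethoxyphenyllithium 8 (not isolated), via lithium keto-phenolate 9 (not isolated)
Conditions: 7 (1.1 equiv), n-BuLi (1.05 equiv), THF, −78 °C, 30 min; 6, −78 °C, 1 h; LiAlH4 (1.0 equiv), −78 → 0 °C, 1 h; H2O/aq NaOH work-up, product used crude
Reagents that add atoms: none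
Why: Bromine–lithium exchange, acyl substitution and hydride reduction in one flask: the aryl ester carbonyl of 6 is far more electrophilic than the alpha-branched, doubly methoxy-donated ketone 9 released as its phenolate, so 8 adds only once at −78 °C, and LiAlH4 reduces 9 before it can epimerise, leaving C3 and C4 untouched while the new carbinol centre may be a mixture because it is erased in step 4.

**Step 4 (key step)**
Reactants: 10 (1RS,2R,3R,4E)-2-(4-chlorobenzyl)-5-(4-chlorophenyl)-1-(2,4-dimethoxyphenyl)-3-(2-hydroxy-4-methoxyphenyl)pent-4-en-1-ol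
Product: 12 (2R,3R,4R)-3-(4-chlorobenzyl)-4-[(E)-2-(4-chlorophenyl)ethenyl]-2-(2,4-dimethoxyphenyl)-7-methoxychroman, via benzylic cation 11 (not isolated)
Conditions: (R)-TRIP (5 mol%; the antipode if it proves to be the matched one), 4 Å molecular sieves, toluene (0.05 M), 0 → 23 °C, 8 h
Reagents that add atoms: none
Why: Proposed new method: a chiral-phosphate contact-ion-pair SN1 cycloetherification of a saturated benzylic alcohol that cannot form a quinone methide, in which TRIP (about as acidic as a pyridinium salt) protonates the very labile 2,4-dimethoxybenzylic hydroxyl of either carbinol epimer, water leaves to give cation 11 held by the phosphate, and the P=O group at the same time accepts a hydrogen bond from the ring A phenol and guides it onto the cation face exposed in the A(1,3)-minimised conformer (H3 eclipsing the aryl plane, the benzyl group anti to the incoming oxygen), so that O1–C2 forms with H2 anti to H3 (2R, all three substituents equatorial), both epimers converge, and the acid is too weak to re-ionise the aryl ether product so the kinetic ratio is kept; the closest known reaction types are the chiral Brønsted acid contact-ion-pair allylic etherification that gives 2H-chromenes, phosphoric acid catalysed additions to quinone methides, and the ordinary acid-catalysed dehydrative cyclisation of 1-aryl-3-(2-hydroxyaryl)propanols to flavans.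

**Step 5**
Reactants: 12 (2R,3R,4R)-3-(4-chlorobenzyl)-4-[(E)-2-(4-chlorophenyl)ethenyl]-2-(2,4-dimethoxyphenyl)-7-methoxychroman
Product: 13 caraganin C
Conditions: Pd2(dba)3 (2 mol%), tBuBrettPhos (5 mol%), KOH (6 equiv), 1,4-dioxane/H2O 4:1, 80 °C, 16 h; then 1 M HCl to pH 5
Reagents that add atoms: potassium hydroxide, [K+].[OH-]
Why: Buchwald-type palladium-catalysed hydroxylation of aryl chlorides: oxidative addition of each C–Cl bond to zerovalent palladium, chloride–hydroxide exchange and C–O reductive elimination from the bulky biarylphosphine complex turn both masked positions into phenols, while the methyl ethers, the ring C ether, the E alkene and the three stereocentres (none acidic enough for aqueous KOH at 80 °C) are not affected.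

**Compound list**
1 | 7-methoxycoumarin | COc1ccc2ccc(=O)oc2c1 | starting material
2 | (E)-2-(4-chlorophenyl)vinylboronic acid | OB(O)/C=C/c1ccc(Cl)cc1 | starting material
3 | (4S)-4-[(E)-2-(4-chlorophenyl)ethenyl]-7-methoxychroman-2-one | COc1ccc2c(c1)OC(=O)C[C@H]2/C=C/c1ccc(Cl)cc1 | intermediate
4 | 4-chlorobenzyl bromide | Clc1ccc(CBr)cc1 | starting material
5 | lithium enolate of 3 | COc1ccc2c(c1)OC([O-])=C[C@H]2/C=C/c1ccc(Cl)cc1.[Li+] | intermediate
6 | (3R,4R)-3-(4-chlorobenzyl)-4-[(E)-2-(4-chlorophenyl)ethenyl]-7-methoxychroman-2-one (3,4-trans) | COc1ccc2c(c1)OC(=O)[C@H](Cc1ccc(Cl)cc1)[C@H]2/C=C/c1ccc(Cl)cc1 | intermediate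
7 | 1-bromo-2,4-dimethoxybenzene | COc1ccc(Br)c(OC)c1 | starting material
8 | 2,4-dimethoxyphenyllithium | [Li]c1ccc(OC)cc1OC | intermediate
9 | lithium phenolate of (2R,3R,4E)-2-(4-chlorobenzyl)-5-(4-chlorophenyl)-1-(2,4-dimethoxyphenyl)-3-(2-hydroxy-4-methoxyphenyl)pent-4-en-1-one | O=C(c1ccc(OC)cc1OC)[C@H](Cc1ccc(Cl)cc1)[C@H](c1ccc(OC)cc1[O-])/C=C/c1ccc(Cl)cc1.[Li+] | intermediate
10 | (1RS,2R,3R,4E)-2-(4-chlorobenzyl)-5-(4-chlorophenyl)-1-(2,4-dimethoxyphenyl)-3-(2-hydroxy-4-methoxyphenyl)pent-4-en-1-ol (both C1 epimers) | OC(c1ccc(OC)cc1OC)[C@H](Cc1ccc(Cl)cc1)[C@H](c1ccc(OC)cc1O)/C=C/c1ccc(Cl)cc1 | intermediate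
11 | 2,4-dimethoxybenzylic cation from 10 (contact ion pair, TRIP phosphate as counter-ion) | COc1ccc([CH+][C@H](Cc2ccc(Cl)cc2)[C@H](c2ccc(OC)cc2O)/C=C/c2ccc(Cl)cc2)c(OC)c1 | intermediate
12 | (2R,3R,4R)-3-(4-chlorobenzyl)-4-[(E)-2-(4-chlorophenyl)ethenyl]-2-(2,4-dimethoxyphenyl)-7-methoxychroman | COc1ccc2c(c1)O[C@@H](c1ccc(OC)cc1OC)[C@H](Cc1ccc(Cl)cc1)[C@H]2/C=C/c1ccc(Cl)cc1 | intermediate
13 | caraganin C, (2R,3R,4R)-2-(2,4-dimethoxyphenyl)-3-(4-hydroxybenzyl)-4-[(E)-2-(4-hydroxyphenyl)ethenyl]-7-methoxychroman | COc1ccc2c(c1)O[C@@H](c1ccc(OC)cc1OC)[C@H](Cc1ccc(O)cc1)[C@H]2/C=C/c1ccc(O)cc1 | target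

**Step count**
Total steps: 5. Longest linear sequence: 5 steps, from 7-methoxycoumarin.

**Steps most likely to fail**

*Step 1.* The 7-methoxy group makes the coumarin a sluggish push–pull acceptor, and the alkenylboronic acid can protodeboronate before it adds.
- The fallback sets out from 2 and comes back at 3. It moves the conjugate alkenylation to the aldehyde oxidation level.
- Bought 2-hydroxy-4-methoxybenzaldehyde F1 is homologated with Ph3P=CHCHO (toluene, 80 °C) to (E)-3-(2-hydroxy-4-methoxyphenyl)prop-2-enal F2.
- Next comes the known organocatalytic conjugate alkenylation of o-hydroxycinnamaldehydes. It uses diphenylprolinol trimethylsilyl ether of the enantiomeric series that gives 4S (20 mol%, CH2Cl2, 23 °C). Iminium activation is combined with delivery of the styryl group from the phenol-bound boronate of 2.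
- This gives the lactol (4S)-4-[(E)-2-(4-chlorophenyl)ethenyl]-7-methoxychroman-2-ol F3.
- TEMPO/PhI(OAc)2 oxidation of the lactol returns lactone 3. The detour costs two more steps.

*Step 3.* The hindered, enolisable lactone may be deprotonated by 8, or may take up a second aryl group.
- The fallback sets out from 6 and comes back at 10. It reverses the order of hydride and aryl.
- i-Bu2AlH (1.1 equiv, toluene, −78 °C), the standard partial reduction of dihydrocoumarins, gives the lactol (3R,4R)-3-(4-chlorobenzyl)-4-[(E)-2-(4-chlorophenyl)ethenyl]-7-methoxychroman-2-ol F4.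
- The open hydroxy-aldehyde form of F4 takes up 8 (2.2 equiv, made from 7 and n-BuLi, THF, −78 → 0 °C) and gives the same diol 10.
- An aldehyde cannot over-add and is much less hindered than the lactone carbonyl.

*Step 4 (the proposed new step).* Three things could go wrong.
- The phosphoric acid may be too weak.
- The chiral anion may be mismatched with the substrate bias.
- The phosphate may deprotonate 11 to the trisubstituted styrene.

The fallback sets out from 10 and comes back at 12. It uses the classical flavan ring closure, a Mitsunobu cyclodehydration (PPh3, DIAD, THF, 0 °C). The carbinol is activated as its alkoxyphosphonium ion under neutral conditions and the ring A phenol is the pronucleophile. With this donor-rich carbinol the phosphonium ion ionises to 11, so both epimers again converge through the same A(1,3)-controlled capture. Any minor 2,3-cis isomer is removed by chromatography. This fallback makes no new compound (entry F0).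

**Further compounds**
F1 | step 1 | 2-hydroxy-4-methoxybenzaldehyde (bought) | COc1ccc(C=O)c(O)c1
F2 | step 1 | (E)-3-(2-hydroxy-4-methoxyphenyl)prop-2-enal | COc1ccc(/C=C/C=O)c(O)c1
F3 | step 1 | (4S)-4-[(E)-2-(4-chlorophenyl)ethenyl]-7-methoxychroman-2-ol (anomer mixture) | COc1ccc2c(c1)OC(O)C[C@H]2/C=C/c1ccc(Cl)cc1
F4 | step 3 | (3R,4R)-3-(4-chlorobenzyl)-4-[(E)-2-(4-chlorophenyl)ethenyl]-7-methoxychroman-2-ol (anomer mixture) | COc1ccc2c(c1)OC(O)[C@H](Cc1ccc(Cl)cc1)[C@H]2/C=C/c1ccc(Cl)cc1
F0 | step 4 | none | none
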